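The data were generated by integration for substances that don't exist; the scatter is artificial.

If target is both made and consumed, a late reading depends on how fast the second step runs against the first, so we begin with that comparison.

| flask | starting material | partner | catalyst | time |
|---|---|---|---|---|
| theta | 0.0800 M | 0.0880 M | 0.00240 M |  |
| zeta | 0.0480 M | 0.0560 M | 0.00240 M |  |
| eta | 0.0800 M | 0.260 M | 0.00240 M |  |
| beta | 0.0800 M | 0.0880 M | 0.00120 M |  |
| alpha | 0.0800 M | 0.180 M | 0.00480 M | 46 min |

- theta run (time / min: [target] / M): 6.6: 0.00867; 13: 0.01360; 20: 0.01735; 26: 0.01939; 33: 0.02045; 39: 0.02125; 46: 0.02150
- zeta run (time / min: [target] / M): 6.6: 0.00435; 13: 0.00694; 20: 0.00958; 26: 0.01087; 33: 0.01202; 39: 0.01287; 46: 0.01312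
- eta run (time / min: [target] / M): 6.6: 0.01317; 13: 0.01651; 20: 0.01663; 26: 0.01548; 33: 0.01364; 39: 0.01223; 46: 0.01045
- beta run (time / min: [target] / M): 6.6: 0.00446; 13: 0.00752; 20: 0.00981; 26: 0.01101; 33: 0.01193; 39: 0.01277; 46: 0.01323

(readings scatter by 2 × 10⁻⁴ M)

- Overall: starting material + partner -> target, with catalyst as catalyst.
- Constant volume, constant temperature.
- A reading of a species includes what of it is bound.
- "The second partner" is partner.
- An order is taken over about fifteen percent of the charge, up and down.

- the power of [catalyst] that the first rate follows, about the charge of the theta run; measure it at two percent of starting material made into target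
- the power of [partner] that the first rate follows, about the charge of the theta run; measure it at two percent of starting material made into target
- target in the alpha run at 46 min, as a share of the starting material charged

The eta run, which has the richest partner charge of the four, falls from 0.01663 M at 20 min to 0.01045 M at 46 min, so target is being lost. We suppose the loss goes as target times partner, and we call its constant the loss constant.

The theta and beta runs give this constant by elimination. Their charges differ in catalyst, and beta's first reading is half of theta's, so we take making as proportional to catalyst. Theta climbs at 7.70 × 10⁻⁴ M min⁻¹ around 0.0111 M of target, and beta climbs at 2.00 × 10⁻⁴ M min⁻¹ around 0.0104 M. If the loss is about equal at these similar levels, it is theta's slope minus twice beta's. Dividing by target and by partner, taken as charge minus target, gives a reading of 0.433 M⁻¹ min⁻¹.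

Adding this loss back to the first readings gives making constants, rate per starting material charged, of 0.0185 min⁻¹ for theta and 0.0342 min⁻¹ for eta. Across that wide span of partner they follow a power of 0.568. For the alpha run this gives making at 0.0555 min⁻¹ and loss at 0.0779 min⁻¹.

Their quotient is the loss ratio, a selectivity factor for the two steps: loss constant times partner, over making constant. Here it is 1.40. The symmetric case, a ratio of one, is our zero: first-order steps with equal constants peak at 36.8 % of the charge.

On our reckoning the loss ratio falls as partner falls, since loss goes as partner and making as the smaller power 0.568. If each target made takes one partner and each target lost takes one more, partner in the alpha run stays at or above its charge less twice the starting material, 0.0200 M, where the ratio is 0.543. A ratio held there from the start gives a peak share of that ratio raised to minus ratio over ratio less one, 48.4 %, our bound from above. The constants held at alpha's charge give 12.4 % at 46 min, our estimate from below. We commit to the middle, 30.4 %.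

The forecast gives 1.04, 0.75 and 42 %, from about 63% formed “with about 30% of that lost”. That share lies inside our bracket, above its middle.

    catalyst + partner ⇌ catalyst-reagent complex, settled at all times (3.450 M⁻¹)
    catalyst-reagent complex + starting material → target + catalyst (57.48 M⁻¹ min⁻¹)
    2 starting material ⇌ idle substrate dimer, settled at all times (5.280 M⁻¹)
    target + partner → side product (0.5118 M⁻¹ min⁻¹)

The flask gives orders of 1.0 and 0.78, and 26.5 % of the charge as target in the alpha run, inside our bracket. The pairing of starting material into the idle substrate dimer makes no difference to this share. In the eta run, the loss ratio at the charge is 3.29, which, held there, reckons a peak of 18.1 %, and the reading at 20 min is 20.8 % of the charge.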